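## Structural features

The target 18 is a C25 bicyclic butenolide. In the skeleton numbering used here, ring A is C1–C5 plus C10 (two methyls on C4, an angular methyl on C10), ring B is C5–C10 (methyl on C8), and a chain C11–C16 runs from C9 to C4 of a furan-2(5H)-one, with a hydroxymethyl branch on C13. The rings share the C5–C10 bond in a cis-fused decalin, and ring B holds a tetrasubstituted C8=C9 olefin directly beside the quaternary C10. There are only two stereocentres, the neighbours C5 (R) and C10 (S), with C5–H and C10–CH3 on the same face; the rest of the stereochemistry is olefinic, C13=C14 with C12 cis to C15 (13E) and C15=C16 trans (15E). The fragile parts are the butenolide (strong base, nucleophiles), the diene–lactone chromophore (light, acid, radical isomerization), the allylic primary alcohol and the tetrasubstituted olefin, which can migrate under strong acid. The real difficulty is the cis ring fusion at a quaternary carbon: cationic closures and equilibrating conditions lean toward the trans series, so C10 must be set kinetically and relative to C5. A smaller problem is the C13=C14 olefin, whose two C13 substituents are both CH2 groups and give no thermodynamic bias. The key step exploits the fact that ring A, the C5 stereocentre, the C10 methyl and a C1=C10 olefin are all present in (R)-α-ionone (1), and that C9 can be leashed to C5 through C6–C7–C8 so that it reaches C10 from one face only.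

## Logic of the disconnections

18 is cut at the C15=C16 double bond into 14 and 16. This is the last bond formed because it joins the base-sensitive lactone to the rest, and the cut separates a C20 enal from a C5 phosphonium unit. The forward olefination must be E-selective, must not open the lactone and must leave the C13=C14 geometry and the free alcohol alone.

16 is cut at its C–P bond to 15 and triphenylphosphine. This is a simple quaternization with no selectivity demand.

14 is cut at the C12–C13 single bond (and at the C14–H bond) into 10 and 11. An anti addition of a C12 carbon nucleophile and a proton across the alkyne of 11 fixes the C13=C14 geometry in the bond-forming step itself, and the propargylic oxygen steers the regiochemistry. The gain is that the whole stereodefined C13–C15 unit comes from one four-carbon alkyne. The demand is that 10 must give a clean organomagnesium reagent (12) and that the acetal (13) must last until it is hydrolysed.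

10 is traced to 9 (C12–Br to C12–OH) and 9 to 8 (O–H to O–Si). These are functional-group changes that keep C12 oxygenated and masked through the earlier steps. They demand neutral conditions because of the acid-sensitive tetrasubstituted olefin.

8 is cut at the C11–H bond with restoration of the C8–O bond, giving 7. A tetrasubstituted ring olefin cannot come directly from a ring closure at C10, but it follows by allylic transposition from an exocyclic C9=C11 olefin next to a C8 carbinol. The demand is hydride delivery at C11 and not at C8, without elimination and without loss of the silyl ether.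

7 is traced to 6 by reopening the C1=C2 olefin, which the ring closure leaves behind as its mechanistic footprint. The demand is reduction of a disubstituted olefin in the presence of a trisubstituted allylic one.

6 is cut at the C9–C10 bond to 5. This is the strategic cut: it removes ring B and the quaternary stereocentre together and leaves a monocyclic enyne whose only fixed stereocentre is C5. The forward step must form the bond at the more substituted olefin carbon, from the face of the C5 tether, and end as a diene.

5 is cut at the C8–C9 bond into 2 and 3 (through 4). A ketone and a three-carbon alkyne result, and the C8 configuration does not matter. The silyl group on O12 is tert-butyldiphenylsilyl so that it withstands the acidic steps and offers a hindered, weakly nucleophilic oxygen.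

2 is traced to 1 by reintroducing the C6=C7 olefin. The forward reduction must be 1,4-selective, spare the ring olefin and not epimerize C5.

## Other disconnections considered

Alternative 1: The cut removes both rings at once, at C4–C5 and C9–C10, and leads to the acyclic (S)-epoxide A1, a Z-olefinic β-keto ester. In the forward step a Lewis acid (MeAlCl2 or SnCl4) would open the epoxide at C4, the Z C5=C10 olefin would add to it, and the enol carbon C9 would close on C10 to give the cis-fused hydroxy keto ester A2.
- In its favour: two rings, two C–C bonds and three stereocentres would arise in one operation from a cheap chain whose single stereocentre comes from a catalytic epoxidation. In bond-forming efficiency this is better than the chosen plan, which closes one ring.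
- Against it here: the cis fusion depends on a concerted anti addition across the Z olefin, and a stepwise cation can drift toward the trans series. The enol oxygen can compete with C9 as terminator. A2 also carries a C3 hydroxyl that the target lacks, an enol at C8 where a methyl is needed, and C11 at the ester level with C12 missing.
- Comparison: the ring fusion rests on conformational bias in a cation, against a geometric constraint in a carbopalladation. Some four to six corrective steps (C3 deoxygenation, enol triflate and methyl cuprate at C8, reduction and one-carbon extension at C11) stand against the three that take 6 to 9. The two plans are equal in that each draws absolute configuration from one early stereocentre.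

Alternative 2: The cut is C1–C10 in ring A, paired with a retrosynthetic reconnection of C3 to C8. This leads to the bridged carbinol A3, a 2-vinylbicyclo[2.2.2]oct-5-en-2-ol whose vinyl group lies over the C9=C10 bridge. Forward, its potassium alkoxide (KH, 18-crown-6) would undergo an anionic oxy-Cope rearrangement through the boat geometry that the bicycle imposes and give, after enolate protonation, the cis-fused ketone A4.
- In its favour: the cis fusion is enforced by geometry as firmly as in the chosen plan, so the two are equal on that point. A4 is better than 6 in one respect: it already has the C8=C9 olefin and the C11–C12 chain, so no transposition is needed.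
- Against it here: A3 is crowded, with a carbinol flanked by two quaternary carbons. The vinyl group must be added to the parent ketone from the face over the olefin, and the new bond forms at a methyl-bearing olefin carbon. Absolute configuration must be created by an asymmetric cycloaddition or a resolution, since no chiral-pool ring is used. The C3 ketone of A4 is foreign to the target and sits next to the gem-dimethyl group, so its removal needs a forcing Wolff–Kishner-type reduction.
- Comparison: after the key step the count is about equal (two steps from A4 to 9 against three from 6), but the longer access to A3 outweighs this.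

Alternative 3: Ring B is cut at C5–C6 and C6–C7 with C6 leaving as CO, and C5 is reconnected to C9. This leads to the cyclopropane-fused lactone A5, in which C9 carries an isopropenyl group (C8, C7) and the C11 carbonyl tied to the C1 oxygen. Forward, [Rh(CO)2Cl]2 under CO would insert into the C5–C9 bond of the vinylcyclopropane, take up CO and close to the β,γ-unsaturated ketone A6.
- In its favour: C9 never leaves the face of ring A, so the cis fusion is as secure as in the chosen plan. The C8=C9 olefin with its methyl arises directly, which is better than the chosen plan. Absolute configuration could be relayed from the C1 carbinol through an intramolecular cyclopropanation.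
- Against it here: A6 holds three functions that the target does not have or has at another level (the C6 ketone, the C1–O bond, C11 as a carboxyl carbon with C12 missing). The β,γ-unsaturated ketone can slip into conjugation and move the olefin. The choice between the C5–C9 and C9–C10 cyclopropane bonds is not assured on so substituted a ring.
- Comparison: mechanistically elegant, but two deoxygenations and a homologation make it clearly longer than the chosen route after the key step.

Key step: step 3

Assumption: 3, 11 and 15 are taken as purchasable reagents, and 5, 6 and 7 are carried as mixtures of C8 epimers, which is harmless because C8 becomes trigonal in step 5.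

## Route

Step 1
Reactants: 1 (R)-α-ionone, (3E)-4-[(1R)-2,6,6-trimethylcyclohex-2-en-1-yl]but-3-en-2-one
Product: 2 4-[(1R)-2,6,6-trimethylcyclohex-2-en-1-yl]butan-2-one
Conditions: [CuH(PPh3)]6 (0.2 equiv, 1.2 equiv hydride), H2O (2 equiv), benzene, rt
Reagents that add atoms: none
Why: Conjugate hydride reduction of the enone by the phosphine-stabilized copper hydride leaves the ring olefin untouched, and the neutral medium avoids the γ-deprotonation that would racemize C5 or pull the ring olefin into conjugation.

Step 2
Reactants: 2 4-[(1R)-2,6,6-trimethylcyclohex-2-en-1-yl]butan-2-one; 3 tert-butyl(diphenyl)(prop-2-yn-1-yloxy)silane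
Product: 5 1-[tert-butyl(diphenyl)silyl]oxy-4-methyl-6-[(1R)-2,6,6-trimethylcyclohex-2-en-1-yl]hex-2-yn-4-ol (both C8 epimers), via lithium acetylide 4 (not isolated)
Conditions: 3, n-BuLi, THF, −78 °C; then 2, −78 → 0 °C; aq NH4Cl
Reagents that add atoms: none
Why: 1,2-Addition of a lithium acetylide to a methyl ketone forms C8–C9; the new C8 centre is not controlled and need not be. The tert-butyldiphenylsilyl ether is preferred to a smaller silyl group because it must survive AcOH at 60 °C and BF3·OEt2 later, and its hindered oxygen is a poor internal nucleophile.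

Step 3
Reactants: 5 1-[tert-butyl(diphenyl)silyl]oxy-4-methyl-6-[(1R)-2,6,6-trimethylcyclohex-2-en-1-yl]hex-2-yn-4-ol
Product: 6 (1Z,4aR,8aS)-1-{2-[tert-butyl(diphenyl)silyl]oxyethylidene}-2,5,5,8a-tetramethyl-1,2,3,4,4a,5,6,8a-octahydronaphthalen-2-ol (both C8 epimers; cis-fused, exocyclic C9=C11 and ring C1=C2 in skeleton numbering)
Conditions: Pd2(dba)3·CHCl3 (2.5 mol%), P(o-tol)3 (10 mol%), AcOH (0.5 equiv), toluene, 60 °C
Reagents that add atoms: none
Why: Zerovalent palladium and AcOH form H–Pd–OAc, which adds syn across the C9≡C11 triple bond with palladium on C9; the vinylpalladium then inserts the C1=C10 ring olefin, and β-hydride loss from C2 releases the 1,4-diene and returns the palladium hydride. The closest known reaction type is the palladium-catalysed Alder-ene cycloisomerization of 1,6- and 1,7-enynes to 1,4-dienes. Ring B closes 6-exo-trig at C10; the 7-endo mode would put palladium on a tertiary carbon and is not expected. C10 is the one new stereocentre and is controlled by C5: C9 is leashed to C5 by a three-atom chain and can reach C10 only from the face that carries the C5–C6 bond, and the suprafacial insertion therefore leaves the C10 methyl cis to C5–H (5R,10S). The step needs palladium on C9, insertion ahead of alkyne oligomerization, and hydride loss toward C2. The first should be secured by chelation of the tethered olefin and the C8 hydroxyl, the second by the fully substituted C8 and the ring, which hold the reacting ends together, and the third by the lack of any other β-hydrogen, since C10 is quaternary. Syn hydropalladation fixes the exocyclic olefin as Z (C12 cis to C8), and both C8 epimers should react because C8 is a spectator here.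

Step 4
Reactants: 6 (1Z,4aR,8aS)-1-{2-[tert-butyl(diphenyl)silyl]oxyethylidene}-2,5,5,8a-tetramethyl-1,2,3,4,4a,5,6,8a-octahydronaphthalen-2-ol
Product: 7 (1Z,4aR,8aS)-1-{2-[tert-butyl(diphenyl)silyl]oxyethylidene}-2,5,5,8a-tetramethyldecahydronaphthalen-2-ol (both C8 epimers)
Conditions: 2-nitrobenzenesulfonylhydrazide (5 equiv), Et3N, CH2Cl2, rt
Reagents that add atoms: none
Why: Diimide transfers H2 in a concerted syn fashion and discriminates strongly by substitution, so the cis-disubstituted C1=C2 olefin should be reduced while the trisubstituted C9=C11 olefin stays; no metal is present that could hydrogenolyse the allylic C–O bonds.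

Step 5
Reactants: 7 (1Z,4aR,8aS)-1-{2-[tert-butyl(diphenyl)silyl]oxyethylidene}-2,5,5,8a-tetramethyldecahydronaphthalen-2-ol
Product: 8 tert-butyl(diphenyl){2-[(4aR,8aS)-2,5,5,8a-tetramethyl-3,4,4a,5,6,7,8,8a-octahydronaphthalen-1-yl]ethoxy}silane
Conditions: Et3SiH (5 equiv), BF3·OEt2 (1.5 equiv), CH2Cl2, −78 → −40 °C
Reagents that add atoms: none
Why: Ionic hydrogenation of a tertiary allylic alcohol: BF3 ionizes C8–OH to the C8–C9–C11 allyl cation, and Et3SiH should deliver hydride to the less hindered terminus C11, giving the more substituted C8=C9 olefin. No stereocentre is formed and the C8 epimers converge.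

Step 6
Reactants: 8 tert-butyl(diphenyl){2-[(4aR,8aS)-2,5,5,8a-tetramethyl-3,4,4a,5,6,7,8,8a-octahydronaphthalen-1-yl]ethoxy}silane
Product: 9 2-[(4aR,8aS)-2,5,5,8a-tetramethyl-3,4,4a,5,6,7,8,8a-octahydronaphthalen-1-yl]ethan-1-ol
Conditions: Bu4NF, THF, rt
Reagents that add atoms: none
Why: Fluoride cleaves the Si–O bond; nothing else in the molecule is sensitive to fluoride or mild base.

Step 7
Reactants: 9 2-[(4aR,8aS)-2,5,5,8a-tetramethyl-3,4,4a,5,6,7,8,8a-octahydronaphthalen-1-yl]ethan-1-ol
Product: 10 (4aR,8aS)-1-(2-bromoethyl)-2,5,5,8a-tetramethyl-3,4,4a,5,6,7,8,8a-octahydronaphthalene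
Conditions: CBr4, PPh3, CH2Cl2, 0 °C
Reagents that add atoms: carbon tetrabromide, BrC(Br)(Br)Br
Why: Appel bromination: bromide displaces the alkoxyphosphonium group by SN2 at the primary carbon under neutral conditions, which leave the tetrasubstituted olefin in place.

Step 8
Reactants: 10 (4aR,8aS)-1-(2-bromoethyl)-2,5,5,8a-tetramethyl-3,4,4a,5,6,7,8,8a-octahydronaphthalene; 11 4,4-diethoxybut-2-yn-1-ol
Product: 14 (2E)-4-hydroxy-3-{2-[(4aR,8aS)-2,5,5,8a-tetramethyl-3,4,4a,5,6,7,8,8a-octahydronaphthalen-1-yl]ethyl}but-2-enal, via Grignard reagent 12 (not isolated), via diethyl acetal 13 (not isolated)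
Conditions: 10, Mg, THF, rt; 11, MeMgCl (1 equiv), THF, 0 °C; combine, CuI (15 mol%), −20 °C → rt; aq NH4Cl; then 1 M HCl, THF, 0 °C
Reagents that add atoms: water, O
Why: Magnesium insertion gives the primary homoallylic Grignard reagent, and its copper-catalysed anti-carbomagnesiation of the propargylic magnesium alkoxide puts the alkyl group on the carbinol-bearing alkyne carbon and magnesium on the distal carbon in a five-membered chelate. Protonation then leaves C12 cis to C15 (13E), and dilute acid in the work-up hydrolyses the allylic acetal to the enal without touching that geometry.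

Step 9
Reactants: 15 4-(bromomethyl)furan-2(5H)-one
Product: 16 [(5-oxo-2,5-dihydrofuran-3-yl)methyl]triphenylphosphonium bromide
Conditions: PPh3, toluene, rt
Reagents that add atoms: triphenylphosphine, c1ccc(cc1)P(c1ccccc1)c1ccccc1
Why: SN2 quaternization of triphenylphosphine by an allylic bromide; the salt should precipitate from toluene.

Step 10
Reactants: 14 (2E)-4-hydroxy-3-{2-[(4aR,8aS)-2,5,5,8a-tetramethyl-3,4,4a,5,6,7,8,8a-octahydronaphthalen-1-yl]ethyl}but-2-enal; 16 [(5-oxo-2,5-dihydrofuran-3-yl)methyl]triphenylphosphonium bromide
Product: 18 4-[(1E,3E)-4-(hydroxymethyl)-6-[(4aR,8aS)-2,5,5,8a-tetramethyl-3,4,4a,5,6,7,8,8a-octahydronaphthalen-1-yl]hexa-1,3-dien-1-yl]furan-2(5H)-one, via phosphorus ylide 17 (not isolated)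
Conditions: 16 (1.4 equiv), NaN(SiMe3)2 (1.3 equiv), THF, −78 °C; then 14, −78 → 0 °C
Reagents that add atoms: none
Why: Wittig olefination of the enal by a vinylogously ester-stabilized ylide, which is expected to favour the E C15=C16 olefin. The ylide is too weakly basic to deprotonate the free alcohol or to disturb C13=C14, and no excess base meets the lactone.

## Compound list

1 | (R)-α-ionone, (3E)-4-[(1R)-2,6,6-trimethylcyclohex-2-en-1-yl]but-3-en-2-one | CC1=CCCC(C)(C)[C@H]1/C=C/C(C)=O | starting material
2 | 4-[(1R)-2,6,6-trimethylcyclohex-2-en-1-yl]butan-2-one | CC1=CCCC(C)(C)[C@H]1CCC(C)=O | intermediate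
3 | tert-butyl(diphenyl)(prop-2-yn-1-yloxy)silane | C#CCO[Si](c1ccccc1)(c1ccccc1)C(C)(C)C | starting material
4 | {3-[tert-butyl(diphenyl)silyl]oxyprop-1-yn-1-yl}lithium | [Li]C#CCO[Si](c1ccccc1)(c1ccccc1)C(C)(C)C | intermediate (not isolated)
5 | 1-[tert-butyl(diphenyl)silyl]oxy-4-methyl-6-[(1R)-2,6,6-trimethylcyclohex-2-en-1-yl]hex-2-yn-4-ol, both C8 epimers | CC1=CCCC(C)(C)[C@H]1CCC(C)(O)C#CCO[Si](c2ccccc2)(c2ccccc2)C(C)(C)C | intermediate
6 | (1Z,4aR,8aS)-1-{2-[tert-butyl(diphenyl)silyl]oxyethylidene}-2,5,5,8a-tetramethyl-1,2,3,4,4a,5,6,8a-octahydronaphthalen-2-ol, both C8 epimers | CC1(O)/C(=C\CO[Si](c3ccccc3)(c3ccccc3)C(C)(C)C)[C@@]2(C)C=CCC(C)(C)[C@H]2CC1 | intermediate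
7 | (1Z,4aR,8aS)-1-{2-[tert-butyl(diphenyl)silyl]oxyethylidene}-2,5,5,8a-tetramethyldecahydronaphthalen-2-ol, both C8 epimers | CC1(O)/C(=C\CO[Si](c3ccccc3)(c3ccccc3)C(C)(C)C)[C@@]2(C)CCCC(C)(C)[C@H]2CC1 | intermediate
8 | tert-butyl(diphenyl){2-[(4aR,8aS)-2,5,5,8a-tetramethyl-3,4,4a,5,6,7,8,8a-octahydronaphthalen-1-yl]ethoxy}silane | CC1=C(CCO[Si](c3ccccc3)(c3ccccc3)C(C)(C)C)[C@@]2(C)CCCC(C)(C)[C@H]2CC1 | intermediate
9 | 2-[(4aR,8aS)-2,5,5,8a-tetramethyl-3,4,4a,5,6,7,8,8a-octahydronaphthalen-1-yl]ethan-1-ol | CC1=C(CCO)[C@@]2(C)CCCC(C)(C)[C@H]2CC1 | intermediate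
10 | (4aR,8aS)-1-(2-bromoethyl)-2,5,5,8a-tetramethyl-3,4,4a,5,6,7,8,8a-octahydronaphthalene | CC1=C(CCBr)[C@@]2(C)CCCC(C)(C)[C@H]2CC1 | intermediate
11 | 4,4-diethoxybut-2-yn-1-ol | CCOC(OCC)C#CCO | starting material
12 | {2-[(4aR,8aS)-2,5,5,8a-tetramethyl-3,4,4a,5,6,7,8,8a-octahydronaphthalen-1-yl]ethyl}magnesium bromide | CC1=C(CC[Mg]Br)[C@@]2(C)CCCC(C)(C)[C@H]2CC1 | intermediate (not isolated)
13 | (2E)-4,4-diethoxy-2-{2-[(4aR,8aS)-2,5,5,8a-tetramethyl-3,4,4a,5,6,7,8,8a-octahydronaphthalen-1-yl]ethyl}but-2-en-1-ol | CC1=C(CC/C(=C\C(OCC)OCC)CO)[C@@]2(C)CCCC(C)(C)[C@H]2CC1 | intermediate (not isolated)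
14 | (2E)-4-hydroxy-3-{2-[(4aR,8aS)-2,5,5,8a-tetramethyl-3,4,4a,5,6,7,8,8a-octahydronaphthalen-1-yl]ethyl}but-2-enal | CC1=C(CC/C(=C\C=O)CO)[C@@]2(C)CCCC(C)(C)[C@H]2CC1 | intermediate
15 | 4-(bromomethyl)furan-2(5H)-one | O=C1C=C(CBr)CO1 | starting material
16 | [(5-oxo-2,5-dihydrofuran-3-yl)methyl]triphenylphosphonium bromide | O=C1C=C(C[P+](c2ccccc2)(c2ccccc2)c2ccccc2)CO1.[Br-] | intermediate
17 | 4-[(triphenyl-λ5-phosphanylidene)methyl]furan-2(5H)-one | O=C1C=C(C=P(c2ccccc2)(c2ccccc2)c2ccccc2)CO1 | intermediate (not isolated)
18 | 4-[(1E,3E)-4-(hydroxymethyl)-6-[(4aR,8aS)-2,5,5,8a-tetramethyl-3,4,4a,5,6,7,8,8a-octahydronaphthalen-1-yl]hexa-1,3-dien-1-yl]furan-2(5H)-one | CC1=C(CC/C(=C\C=C\C2=CC(=O)OC2)CO)[C@@]2(C)CCCC(C)(C)[C@H]2CC1 | target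

## Step count and least certain steps

Total step count: 10. Longest linear sequence: 9 steps (steps 1–8 and 10, from 1); step 9 is a one-step side branch.

Step 3 (key step). The most likely failure is slow migratory insertion into the trisubstituted ring olefin, where a quaternary carbon is being made, so that the vinylpalladium is diverted into alkyne oligomerization. Hydropalladation with the opposite regiochemistry and β-elimination of the C8 hydroxyl toward an allene are the other two risks. The fallback sets out from 5 and returns at 8; it fixes the metal on C9 beforehand and enters the same insertion by oxidative addition: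
- Bu3SnH with catalytic [Cp*RuCl]4 (CH2Cl2, rt) should give a hydroxyl-directed trans-hydrostannation with tin on C9, forming the (2Z)-3-stannyl allylic alcohol F1.
- I2 (CH2Cl2, 0 °C) converts it into the (2Z)-vinyl iodide F2.
- A Heck cyclization (Pd(OAc)2, PPh3, Ag2CO3, MeCN, 70 °C) closes ring B with the same facial constraint and gives the E-ethylidene diene carbinol F3.
- Diimide as in step 4 gives the E-ethylidene carbinol F4, and Et3SiH/BF3·OEt2 as in step 5 gives 8, because the olefin geometry is erased in the transposition.

Step 5. The risks are capture of the allyl cation at C8 instead of C11, proton loss to a diene, and attack of the cis-disposed ether oxygen on C8 with loss of silicon. The fallback sets out from 7 and returns at 8, avoiding a free carbocation. Acetylation (Ac2O, DMAP, Et3N, CH2Cl2, 40 °C) gives the tertiary allylic acetate F5. Pd(PPh3)4 (5 mol%) with LiBHEt3 in THF then forms the π-allyl complex of divalent palladium, and hydride should attack its less substituted terminus C11.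

Step 8. The risk is displacement of an ethoxy group in an SN2′ sense (the acetal is propargylic), which would bypass the chelate and lose the geometry control, or a sluggish addition of the hindered Grignard reagent with protonation instead. The fallback sets out from 10 and returns at 14, with the geometry set in a separate reagent:
- Zinc insertion (Zn, LiCl, THF) gives the alkylzinc bromide F6.
- Negishi coupling (Pd(OAc)2, SPhos, THF, rt) with (2Z)-4-[tert-butyl(dimethyl)silyl]oxy-3-iodobut-2-en-1-ol F7 gives the (2E)-allylic alcohol F8. F7 is the product of trans-hydroalumination of the matching monosilylated butynediol with NaAlH2(OCH2CH2OMe)2, then I2.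
- MnO2 (CH2Cl2) oxidizes it to the silyl-protected enal F9, and HF·pyridine (THF, 0 °C) removes the silyl group to give 14.

Step 10. The risks are incomplete E selectivity at C15=C16 and base-induced opening or deconjugation of the butenolide. An iodine-catalysed correction is not advisable because it could also scramble C13=C14. The fallback sets out from 14 and returns at 18, with the olefin geometry made before the lactone is attached. Takai iodo-olefination (CrCl2, CHI3, THF, 0 °C) gives the (2E,4E)-dienyl iodide F10. Stille coupling with 4-(tributylstannyl)furan-2(5H)-one F11 (Pd2(dba)3, AsPh3, CuI, NMP, rt) then gives 18 under neutral conditions.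

## Further compounds

F1 | step 3 | (2Z)-1-[tert-butyl(diphenyl)silyl]oxy-4-methyl-3-(tributylstannyl)-6-[(1R)-2,6,6-trimethylcyclohex-2-en-1-yl]hex-2-en-4-ol | CC1=CCCC(C)(C)[C@H]1CCC(C)(O)/C(=C/CO[Si](c2ccccc2)(c2ccccc2)C(C)(C)C)[Sn](CCCC)(CCCC)CCCC
F2 | step 3 | (2Z)-1-[tert-butyl(diphenyl)silyl]oxy-3-iodo-4-methyl-6-[(1R)-2,6,6-trimethylcyclohex-2-en-1-yl]hex-2-en-4-ol | CC1=CCCC(C)(C)[C@H]1CCC(C)(O)/C(I)=C/CO[Si](c2ccccc2)(c2ccccc2)C(C)(C)C
F3 | step 3 | (1E,4aR,8aS)-1-{2-[tert-butyl(diphenyl)silyl]oxyethylidene}-2,5,5,8a-tetramethyl-1,2,3,4,4a,5,6,8a-octahydronaphthalen-2-ol | CC1(O)/C(=C/CO[Si](c3ccccc3)(c3ccccc3)C(C)(C)C)[C@@]2(C)C=CCC(C)(C)[C@H]2CC1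
F4 | step 3 | (1E,4aR,8aS)-1-{2-[tert-butyl(diphenyl)silyl]oxyethylidene}-2,5,5,8a-tetramethyldecahydronaphthalen-2-ol | CC1(O)/C(=C/CO[Si](c3ccccc3)(c3ccccc3)C(C)(C)C)[C@@]2(C)CCCC(C)(C)[C@H]2CC1
F5 | step 5 | (1Z,4aR,8aS)-1-{2-[tert-butyl(diphenyl)silyl]oxyethylidene}-2,5,5,8a-tetramethyldecahydronaphthalen-2-yl acetate | CC1(OC(C)=O)/C(=C\CO[Si](c3ccccc3)(c3ccccc3)C(C)(C)C)[C@@]2(C)CCCC(C)(C)[C@H]2CC1
F6 | step 8 | {2-[(4aR,8aS)-2,5,5,8a-tetramethyl-3,4,4a,5,6,7,8,8a-octahydronaphthalen-1-yl]ethyl}zinc bromide | CC1=C(CC[Zn]Br)[C@@]2(C)CCCC(C)(C)[C@H]2CC1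
F7 | step 8 | (2Z)-4-[tert-butyl(dimethyl)silyl]oxy-3-iodobut-2-en-1-ol | OC/C=C(\I)CO[Si](C)(C)C(C)(C)C
F8 | step 8 | (2E)-3-({[tert-butyl(dimethyl)silyl]oxy}methyl)-5-[(4aR,8aS)-2,5,5,8a-tetramethyl-3,4,4a,5,6,7,8,8a-octahydronaphthalen-1-yl]pent-2-en-1-ol | CC1=C(CC/C(CO[Si](C)(C)C(C)(C)C)=C\CO)[C@@]2(C)CCCC(C)(C)[C@H]2CC1
F9 | step 8 | (2E)-3-({[tert-butyl(dimethyl)silyl]oxy}methyl)-5-[(4aR,8aS)-2,5,5,8a-tetramethyl-3,4,4a,5,6,7,8,8a-octahydronaphthalen-1-yl]pent-2-enal | CC1=C(CC/C(CO[Si](C)(C)C(C)(C)C)=C\C=O)[C@@]2(C)CCCC(C)(C)[C@H]2CC1
F10 | step 10 | (2E,4E)-5-iodo-2-{2-[(4aR,8aS)-2,5,5,8a-tetramethyl-3,4,4a,5,6,7,8,8a-octahydronaphthalen-1-yl]ethyl}penta-2,4-dien-1-ol | CC1=C(CC/C(=C\C=C\I)CO)[C@@]2(C)CCCC(C)(C)[C@H]2CC1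
F11 | step 10 | 4-(tributylstannyl)furan-2(5H)-one | CCCC[Sn](CCCC)(CCCC)C1=CC(=O)OC1
A1 | alternative 1 | methyl (6Z)-9-[(2S)-3,3-dimethyloxiran-2-yl]-7-methyl-3-oxonon-6-enoate | COC(=O)CC(=O)CC/C=C(C)\CC[C@@H]1OC1(C)C
A2 | alternative 1 | cis-fused bicyclic hydroxy β-keto ester, enol form, with C3–OH, C5–H and C10–CH3 on one face | OC1=C(C(=O)OC)[C@@]2(C)CC[C@H](O)C(C)(C)[C@H]2CC1
A3 | alternative 2 | 6-{2-[tert-butyl(dimethyl)silyl]oxyethyl}-1,3,3,5-tetramethyl-2-vinylbicyclo[2.2.2]oct-5-en-2-ol, vinyl syn to the olefin bridge | C=C[C@]1(O)C(C)(C)[C@H]2CC[C@]1(C)C(CCO[Si](C)(C)C(C)(C)C)=C2C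
A4 | alternative 2 | cis-fused decalin C3 ketone with C8=C9 and a 2-[tert-butyl(dimethyl)silyl]oxyethyl chain on C9 | CC1=C(CCO[Si](C)(C)C(C)(C)C)[C@@]2(C)CCC(=O)C(C)(C)[C@H]2CC1
A5 | alternative 3 | cyclopropane-fused γ-lactone with isopropenyl and the C11 carbonyl on C9 of the C5–C9–C10 cyclopropane | CC(=C)[C@@]12C(=O)O[C@H]3CCC(C)(C)[C@@H]1[C@@]23C
A6 | alternative 3 | cis-fused decalin C6 ketone with C8=C9 and the C11 lactone to the C1 oxygen | CC1=C2C(=O)O[C@H]3CCC(C)(C)[C@@H](C(=O)C1)[C@@]23C
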